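## Retrosynthetic overview

1. Last stage: one hydrogenolysis removes four benzyl groups. Before it the ring A O2 is methylated, which is possible because O2 is the only hydroxyl set free when the depside ester is made.
2. Depside C(=O)–O bond: a 7-benzyloxy benzodioxinone (ring A), opened by light to a quinone ketene, acylates O3 of a ring B phenol whose O2, O4 and carboxyl carry benzyl groups.
3. Ring B O3 comes from a 3-formyl group by Baeyer–Villiger oxidation. The formyl group enters ortho to the 2-OH of a benzyl 4-benzyloxy-6-propylsalicylate, itself made by benzyl alcoholysis of the same benzodioxinone.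
4. Feature that carries the plan: ring A (C1 with the ester carbonyl, O on C2 and C4, propyl on C6) and ring B share the 2,4-dioxygenated 6-propylbenzoate pattern of a folded 3,5,7-trioxodecanoate. With the carboxyl and the C3 enol oxygen (later O2) held in one dioxinone, aldol aromatization of a diketo-dioxinone closes the C1–C6 bond and leaves only the 4-OH free.
5. The diketo-dioxinone comes from 2,2,6-trimethyl-4H-1,3-dioxin-4-one by two C-acylations. One carbocycle-forming event is needed, and its product supplies both rings.

Key step: step 3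

Remark on the chemistry: the target has no stereocentre. Because ring B has the same carbon skeleton as ring A, the product of step 4 is divided: one part is converted into the ring B phenol (steps 5 to 8), the other is kept as the ring A acyl donor for step 9.

## Route

Step 1
Reactants: 1 2,2,6-trimethyl-4H-1,3-dioxin-4-one
Product: 3 2,2-dimethyl-6-(2-oxopropyl)-4H-1,3-dioxin-4-one, via lithium dienolate 2 (not isolated)
Conditions: LiN(SiMe3)2, THF, −78 °C; AcCl (0.5 equiv), −78 °C; aq. NH4Cl
Reagents that add atoms: acetyl chloride, CC(Cl)=O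
Why: The lithium dienolate is acylated at its γ-carbon (the former 6-methyl group) in a Claisen-type C-acylation, and the twofold excess of enolate takes up the proton of the more acidic product so that diacylation is held back.

Step 2
Reactants: 3 2,2-dimethyl-6-(2-oxopropyl)-4H-1,3-dioxin-4-one; 4 N-methoxy-N-methylbutanamide
Product: 6 2,2-dimethyl-6-(2,4-dioxoheptyl)-4H-1,3-dioxin-4-one, via dilithium bis-enolate 5 (not isolated)
Conditions: LiN(iPr)2 (2.2 equiv), THF, −78 °C; then 4, −78 to −20 °C; 1 M HCl
Reagents that add atoms: none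
Why: Double deprotonation gives a dianion whose terminal carbanion (the former acetyl CH3), formed last and least stabilized, attacks the N-methoxy-N-methylamide in a Claisen condensation, and the chelated tetrahedral adduct lasts until the acid quench so that no second acylation can follow.

Step 3
Reactants: 6 2,2-dimethyl-6-(2,4-dioxoheptyl)-4H-1,3-dioxin-4-one
Product: 8 7-hydroxy-2,2-dimethyl-5-propyl-4H-1,3-benzodioxin-4-one, via aldol adduct 7 (not isolated)
Conditions: Et3N, CH2Cl2, rt
Reagents that add atoms: none
Why: Et3N removes a proton from the CH2 between the dioxinone and the first ketone, and the vinylogous enolate reacts through the dioxinone ring carbon (chain C2) with the propyl ketone carbonyl (chain C7); the closest known reaction type is the base-mediated aldol aromatization of diketo-dioxinones to acetonide-protected resorcylates. Ring A closes in a 6-(enolendo)-exo-trig aldol mode to carbinol 7, which loses water by E1cB elimination, and enolization of the remaining ring ketone gives the phenol. The carbinol centre of 7 forms racemic and is destroyed by the dehydration, so no stereocontrol is needed. The step needs aldol folding to win over Claisen folding and over O-cyclization to a pyranone. The substrate secures this: the carboxyl carbon is locked in the dioxinone ring trans to the chain across the C2=C3 double bond and is a poor electrophile, O3 is tied in the acetal, and every other carbon-to-carbonyl combination would give a four-membered ring. The amine base at room temperature also avoids cycloreversion of the dioxinone to an acylketene.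

Step 4
Reactants: 8 7-hydroxy-2,2-dimethyl-5-propyl-4H-1,3-benzodioxin-4-one
Product: 9 7-(benzyloxy)-2,2-dimethyl-5-propyl-4H-1,3-benzodioxin-4-one
Conditions: BnBr, K2CO3, acetone, reflux
Reagents that add atoms: benzyl bromide, BrCc1ccccc1
Why: Williamson etherification of the only free phenol, with the carboxyl and O2 still tied in the acetonide, which is stable to carbonate in acetone.

Step 5
Reactants: 9 7-(benzyloxy)-2,2-dimethyl-5-propyl-4H-1,3-benzodioxin-4-one
Product: 10 benzyl 4-(benzyloxy)-2-hydroxy-6-propylbenzoate
Conditions: BnOH, NaH, THF, 0 °C to rt; then 1 M HCl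
Reagents that add atoms: benzyl alcohol, OCc1ccccc1
Why: Alkoxide transesterification of the lactone-acetal, in which addition of benzyl oxide to C4 and loss of acetone from the hemiketal alkoxide leave the 2-phenoxide, and benzyl oxide is chosen so that any attack on the new ester is degenerate.

Step 6
Reactants: 10 benzyl 4-(benzyloxy)-2-hydroxy-6-propylbenzoate
Product: 12 benzyl 4-(benzyloxy)-3-formyl-2-hydroxy-6-propylbenzoate, via hydroxymethyl intermediate 11 (not isolated)
Conditions: MgCl2, Et3N, (CH2O)n, MeCN, reflux; then 1 M HCl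
Reagents that add atoms: paraformaldehyde (as formaldehyde), C=O
Why: Magnesium-phenoxide-directed ortho-formylation (Casnati–Skattebøl type) delivers formaldehyde inside the chelate to C3, the only free ortho position of the 2-OH and also ortho to the 4-benzyloxy group, and the salicyl alkoxide 11 is oxidized to the aldehyde by hydride transfer to a second formaldehyde.

Step 7
Reactants: 12 benzyl 4-(benzyloxy)-3-formyl-2-hydroxy-6-propylbenzoate
Product: 13 benzyl 2,4-bis(benzyloxy)-3-formyl-6-propylbenzoate
Conditions: BnBr, K2CO3, DMF, 60 °C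
Reagents that add atoms: benzyl bromide, BrCc1ccccc1
Why: Williamson benzylation of the doubly hydrogen-bonded 2-OH, which needs carbonate in DMF with warming and meets no other acidic site.

Step 8
Reactants: 13 benzyl 2,4-bis(benzyloxy)-3-formyl-6-propylbenzoate
Product: 15 benzyl 2,4-bis(benzyloxy)-3-hydroxy-6-propylbenzoate, via aryl formate 14 (not isolated)
Conditions: mCPBA, CH2Cl2, 0 °C to rt; then Et3N, MeOH, rt
Reagents that add atoms: 3-chloroperbenzoic acid, OOC(=O)c1cccc(Cl)c1
Why: Baeyer–Villiger (Dakin-type) oxidation of an aldehyde flanked by two alkoxy groups, in which the electron-rich aryl group migrates to give formate 14, and mild methanolysis cleaves the formate while the di-ortho-substituted benzyl ester stays intact.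

Step 9
Reactants: 9 7-(benzyloxy)-2,2-dimethyl-5-propyl-4H-1,3-benzodioxin-4-one; 15 benzyl 2,4-bis(benzyloxy)-3-hydroxy-6-propylbenzoate
Product: 17 benzyl 2,4-bis(benzyloxy)-3-{[4-(benzyloxy)-2-hydroxy-6-propylbenzoyl]oxy}-6-propylbenzoate, via quinone ketene 16 (not isolated)
Conditions: hν (300 nm), CH2Cl2, rt, Ar; 9 in 1.5-fold excess
Reagents that add atoms: none
Why: Photochemical [4+2] cycloreversion of the benzodioxinone expels acetone and gives quinone ketene 16, whose unhindered sp carbon should be trapped by O–H addition of phenol 15 despite its two ortho benzyloxy groups, a known way to salicylate esters that here also releases the ring A 2-OH.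

Step 10
Reactants: 17 benzyl 2,4-bis(benzyloxy)-3-{[4-(benzyloxy)-2-hydroxy-6-propylbenzoyl]oxy}-6-propylbenzoate
Product: 18 benzyl 2,4-bis(benzyloxy)-3-{[4-(benzyloxy)-2-methoxy-6-propylbenzoyl]oxy}-6-propylbenzoate
Conditions: MeI, K2CO3, acetone, 40 °C
Reagents that add atoms: iodomethane, CI
Why: Williamson methylation of the single free, chelated phenol under anhydrous carbonate conditions, which offer no nucleophile able to cleave the aryl ester.

Step 11
Reactants: 18 benzyl 2,4-bis(benzyloxy)-3-{[4-(benzyloxy)-2-methoxy-6-propylbenzoyl]oxy}-6-propylbenzoate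
Product: 19 2,4-dihydroxy-3-[(4-hydroxy-2-methoxy-6-propylbenzoyl)oxy]-6-propylbenzoic acid
Conditions: H2 (1 atm), Pd/C, EtOAc, rt
Reagents that add atoms: none
Why: Heterogeneous hydrogenolysis cleaves the three benzyl ethers and the benzyl ester at neutral pH and room temperature, where the depside ester, the methyl ether and the decarboxylation-prone salicylic acid should survive.

## Compound list

1 | 2,2,6-trimethyl-4H-1,3-dioxin-4-one | CC1=CC(=O)OC(C)(C)O1 | starting material
2 | lithium 2,2-dimethyl-6-methylidene-6H-1,3-dioxin-4-olate (lithium dienolate, not isolated) | [Li]OC1=CC(=C)OC(C)(C)O1 | intermediate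
3 | 2,2-dimethyl-6-(2-oxopropyl)-4H-1,3-dioxin-4-one | CC(=O)CC1=CC(=O)OC(C)(C)O1 | intermediate
4 | N-methoxy-N-methylbutanamide | CCCC(=O)N(C)OC | starting material
5 | dilithium bis-enolate of 3 (not isolated) | C=C(O[Li])C=C1C=C(O[Li])OC(C)(C)O1 | intermediate
6 | 2,2-dimethyl-6-(2,4-dioxoheptyl)-4H-1,3-dioxin-4-one | CCCC(=O)CC(=O)CC1=CC(=O)OC(C)(C)O1 | intermediate
7 | 5-hydroxy-2,2-dimethyl-5-propyl-5,6-dihydro-4H-1,3-benzodioxine-4,7(8H)-dione (racemic aldol adduct, not isolated) | CCCC1(O)CC(=O)CC2=C1C(=O)OC(C)(C)O2 | intermediate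
8 | 7-hydroxy-2,2-dimethyl-5-propyl-4H-1,3-benzodioxin-4-one | CCCc1cc(O)cc2OC(C)(C)OC(=O)c12 | intermediate
9 | 7-(benzyloxy)-2,2-dimethyl-5-propyl-4H-1,3-benzodioxin-4-one | CCCc1cc(OCc3ccccc3)cc2OC(C)(C)OC(=O)c12 | intermediate
10 | benzyl 4-(benzyloxy)-2-hydroxy-6-propylbenzoate | CCCc1cc(OCc2ccccc2)cc(O)c1C(=O)OCc1ccccc1 | intermediate
11 | benzyl 4-(benzyloxy)-2-hydroxy-3-(hydroxymethyl)-6-propylbenzoate (present as its magnesium salt, not isolated) | CCCc1cc(OCc2ccccc2)c(CO)c(O)c1C(=O)OCc1ccccc1 | intermediate
12 | benzyl 4-(benzyloxy)-3-formyl-2-hydroxy-6-propylbenzoate | CCCc1cc(OCc2ccccc2)c(C=O)c(O)c1C(=O)OCc1ccccc1 | intermediate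
13 | benzyl 2,4-bis(benzyloxy)-3-formyl-6-propylbenzoate | CCCc1cc(OCc2ccccc2)c(C=O)c(OCc2ccccc2)c1C(=O)OCc1ccccc1 | intermediate
14 | benzyl 2,4-bis(benzyloxy)-3-(formyloxy)-6-propylbenzoate (not isolated) | CCCc1cc(OCc2ccccc2)c(OC=O)c(OCc2ccccc2)c1C(=O)OCc1ccccc1 | intermediate
15 | benzyl 2,4-bis(benzyloxy)-3-hydroxy-6-propylbenzoate | CCCc1cc(OCc2ccccc2)c(O)c(OCc2ccccc2)c1C(=O)OCc1ccccc1 | intermediate
16 | 3-(benzyloxy)-6-(oxomethylidene)-5-propylcyclohexa-2,4-dien-1-one (quinone ketene, not isolated) | CCCC1=CC(OCc2ccccc2)=CC(=O)C1=C=O | intermediate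
17 | benzyl 2,4-bis(benzyloxy)-3-{[4-(benzyloxy)-2-hydroxy-6-propylbenzoyl]oxy}-6-propylbenzoate | CCCc1cc(OCc2ccccc2)cc(O)c1C(=O)Oc1c(OCc2ccccc2)cc(CCC)c(C(=O)OCc2ccccc2)c1OCc1ccccc1 | intermediate
18 | benzyl 2,4-bis(benzyloxy)-3-{[4-(benzyloxy)-2-methoxy-6-propylbenzoyl]oxy}-6-propylbenzoate | CCCc1cc(OCc2ccccc2)cc(OC)c1C(=O)Oc1c(OCc2ccccc2)cc(CCC)c(C(=O)OCc2ccccc2)c1OCc1ccccc1 | intermediate
19 | 2,4-dihydroxy-3-[(4-hydroxy-2-methoxy-6-propylbenzoyl)oxy]-6-propylbenzoic acid | CCCc1cc(O)cc(OC)c1C(=O)Oc1c(O)cc(CCC)c(C(=O)O)c1O | target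

## Step count and risks

Total step count: 11. Longest linear sequence: 11 steps (1 to 9, on to 15, then to 19). The ring A branch alone runs 7 steps (steps 1 to 4 and 9 to 11).

Steps most likely to fail:

**Step 9 (photochemical depside formation).** O–H addition of the di-ortho-substituted phenol to the quinone ketene may be slow. The ketene then recloses with acetone, or is intercepted by traces of water or by the chelated phenol of the product, and long irradiation may erode benzyl ethers. The fallback sets out from 9 and comes back at 18. Methanolysis of 9 (NaOMe, MeOH, 50 °C) should give methyl 4-(benzyloxy)-2-hydroxy-6-propylbenzoate F1. Methylation (MeI, K2CO3, DMF) should give methyl 4-(benzyloxy)-2-methoxy-6-propylbenzoate F2. Saponification of the hindered ester (KOH, DMSO–H2O, 90 °C) should give 4-(benzyloxy)-2-methoxy-6-propylbenzoic acid F3. F3 is then condensed with phenol 15 through its mixed trifluoroacetic anhydride ((CF3CO)2O, toluene, rt) to give 18 directly, so that step 10 falls away.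

**Step 3 (aldol aromatization).** Dehydration of the aldol adduct may stall, the dioxinone may lose acetone to an acylketene that condenses without control, and intermolecular aldol reactions of the triketide may compete at higher concentration. The fallback sets out from 6 and comes back at 8. Heating 6 with benzyl alcohol in toluene (110 °C) should release acetone and trap the acylketene as benzyl 3,5,7-trioxodecanoate F4. Aldol aromatization of the open triketo ester under mild carbonate conditions (K2CO3, iPrOH, then HCl) should give benzyl 2,4-dihydroxy-6-propylbenzoate F5. Hydrogenolysis (H2, Pd/C, EtOAc) should give 2,4-dihydroxy-6-propylbenzoic acid F6. Acetonide formation (acetone, (CF3CO)2O, CF3CO2H, 0 °C to rt) returns 8.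

**Step 6 (ortho-formylation).** C–C bond formation at the chelated, ester-deactivated magnesium phenoxide may be sluggish. Starting material then returns, or the hydroxymethyl stage over-reacts to diarylmethane-type condensation. The fallback sets out from 10 and comes back at 12. O-Allylation (allyl bromide, K2CO3, DMF) should give benzyl 4-(benzyloxy)-2-(prop-2-en-1-yloxy)-6-propylbenzoate F7. Aromatic Claisen rearrangement (N,N-diethylaniline, 190 °C) should carry the allyl group to C3, the only open ortho position, giving benzyl 4-(benzyloxy)-2-hydroxy-3-(prop-2-en-1-yl)-6-propylbenzoate F8. Double-bond migration (PdCl2(MeCN)2, toluene, 60 °C) should give benzyl 4-(benzyloxy)-2-hydroxy-3-[(1E)-prop-1-en-1-yl]-6-propylbenzoate F9. Lemieux–Johnson cleavage (OsO4 cat., NaIO4, 2,6-lutidine, dioxane–H2O) should then give aldehyde 12.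

## Further compounds

F1 | step 9 | methyl 4-(benzyloxy)-2-hydroxy-6-propylbenzoate | CCCc1cc(OCc2ccccc2)cc(O)c1C(=O)OC
F2 | step 9 | methyl 4-(benzyloxy)-2-methoxy-6-propylbenzoate | CCCc1cc(OCc2ccccc2)cc(OC)c1C(=O)OC
F3 | step 9 | 4-(benzyloxy)-2-methoxy-6-propylbenzoic acid | CCCc1cc(OCc2ccccc2)cc(OC)c1C(=O)O
F4 | step 3 | benzyl 3,5,7-trioxodecanoate | CCCC(=O)CC(=O)CC(=O)CC(=O)OCc1ccccc1
F5 | step 3 | benzyl 2,4-dihydroxy-6-propylbenzoate | CCCc1cc(O)cc(O)c1C(=O)OCc1ccccc1
F6 | step 3 | 2,4-dihydroxy-6-propylbenzoic acid | CCCc1cc(O)cc(O)c1C(=O)O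
F7 | step 6 | benzyl 4-(benzyloxy)-2-(prop-2-en-1-yloxy)-6-propylbenzoate | CCCc1cc(OCc2ccccc2)cc(OCC=C)c1C(=O)OCc1ccccc1
F8 | step 6 | benzyl 4-(benzyloxy)-2-hydroxy-3-(prop-2-en-1-yl)-6-propylbenzoate | CCCc1cc(OCc2ccccc2)c(CC=C)c(O)c1C(=O)OCc1ccccc1
F9 | step 6 | benzyl 4-(benzyloxy)-2-hydroxy-3-[(1E)-prop-1-en-1-yl]-6-propylbenzoate | CCCc1cc(OCc2ccccc2)c(/C=C/C)c(O)c1C(=O)OCc1ccccc1
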